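**Retrosynthetic overview**
1. Target 25 ⇐ tetra-MOM isoflavone 24 by removing all four MOM groups in the last step. Both prenyl groups are carried in from the building blocks.
2. The pyranone ring is the only ring that is built, and it is built last. 24 ⇐ 2-hydroxydeoxybenzoin 22 plus one carbon (C2) from DMF-DMA, followed by O-cyclisation.
3. 22 ⇐ β-keto allyl ester 19 (Pd(0) removes both allyl groups, then CO2 is lost) ⇐ oxidation of aldol adduct 18.
4. Key C–C bond (C3–C4): the lithium enolate of allyl arylacetate 9 (ring B) adds to benzaldehyde 16 (ring A) in an intermolecular aldol addition.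
5. 9 ⇐ resorcinol through two directed lithiations. 16 ⇐ 2,4,6-trihydroxybenzaldehyde through O-prenylation and a para-Claisen–Cope shift, which leaves the future O1 oxygen differentiated.

**Assumption:** the target has no stereocentre and no stereogenic double bond, so only one stereoisomer exists. The transient stereocentres in 13, 14 and 18–20 are carried as mixtures and are all erased later. Abbreviations: MOM = CH2OCH3; prenyl = 3-methylbut-2-enyl.

**Step 1**
Reactants: 1 resorcinol
Product: 2 1,3-bis(methoxymethoxy)benzene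
Conditions: NaH (2.5 equiv), MOMCl (2.4 equiv), DMF, 0 °C → rt
Reagents that add atoms: chloromethyl methyl ether (MOMCl), COCCl
Why: Williamson-type O-alkylation (MOM protection) of the bis-phenoxide with a very reactive α-chloro ether, installing groups that later direct metalation.

**Step 2**
Reactants: 2 1,3-bis(methoxymethoxy)benzene
Product: 4 1,3-bis(methoxymethoxy)-2-(3-methylbut-2-enyl)benzene, via aryllithium 3 (not isolated)
Conditions: n-BuLi (1.1 equiv), THF, 0 °C → rt, 1 h; CuI (10 mol %), prenyl bromide, −78 °C → rt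
Reagents that add atoms: prenyl bromide (1-bromo-3-methylbut-2-ene), CC(C)=CCBr
Why: Directed ortho-metalation removes the C2–H flanked by two chelating OMOM groups, and the aryl metal displaces the primary allylic bromide by SN2 to give the linear prenyl arene.

**Step 3**
Reactants: 4 1,3-bis(methoxymethoxy)-2-(3-methylbut-2-enyl)benzene
Product: 6 2-[2,4-bis(methoxymethoxy)-3-(3-methylbut-2-enyl)phenyl]ethanol, via aryllithium 5 (not isolated)
Conditions: n-BuLi (1.2 equiv), TMEDA, THF, 0 °C, 1.5 h; ethylene oxide (3 M in THF, 3 equiv), −78 °C → rt; H2O quench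
Reagents that add atoms: ethylene oxide (oxirane), C1CO1
Why: A second directed ortho-metalation, with C2 blocked, is steered by OMOM coordination to the neighbouring ring C–H (both such sites are equivalent), and the aryllithium opens the epoxide.

**Step 4**
Reactants: 6 2-[2,4-bis(methoxymethoxy)-3-(3-methylbut-2-enyl)phenyl]ethanol
Product: 8 2-[2,4-bis(methoxymethoxy)-3-(3-methylbut-2-enyl)phenyl]acetic acid, via arylacetaldehyde 7 (not isolated)
Conditions: TEMPO (20 mol %), PhI(OAc)2 (2.5 equiv), MeCN–H2O 1:1, rt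
Reagents that add atoms: water, O
Why: The TEMPO/PhI(OAc)2 oxoammonium oxidation takes the primary alcohol through the aldehyde hydrate to the acid without chlorine species or strong acid, so the prenyl alkene, the electron-rich ring and the MOM acetals survive.

**Step 5**
Reactants: 8 2-[2,4-bis(methoxymethoxy)-3-(3-methylbut-2-enyl)phenyl]acetic acid
Product: 9 allyl 2-[2,4-bis(methoxymethoxy)-3-(3-methylbut-2-enyl)phenyl]acetate
Conditions: allyl bromide (1.2 equiv), K2CO3, DMF, rt
Reagents that add atoms: allyl bromide, C=CCBr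
Why: SN2 O-alkylation of the carboxylate gives an ester that activates the benzylic CH2 for enolisation and can be removed later under neutral Pd(0) conditions.

**Step 6**
Reactants: 10 2,4,6-trihydroxybenzaldehyde
Product: 11 2-hydroxy-4,6-bis(methoxymethoxy)benzaldehyde
Conditions: MOMCl (2.1 equiv), K2CO3, acetone, 0 °C → rt
Reagents that add atoms: chloromethyl methyl ether (MOMCl), COCCl
Why: In this selective MOM protection the 4-OH and one ortho OH are alkylated, while the last ortho OH is held in a strong hydrogen bond to the formyl group and stays free at this stoichiometry.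

**Step 7**
Reactants: 11 2-hydroxy-4,6-bis(methoxymethoxy)benzaldehyde
Product: 12 2,4-bis(methoxymethoxy)-6-(3-methylbut-2-enyloxy)benzaldehyde
Conditions: prenyl bromide (1.3 equiv), K2CO3, DMF, 40 °C
Reagents that add atoms: prenyl bromide (1-bromo-3-methylbut-2-ene), CC(C)=CCBr
Why: Williamson ether synthesis, because in a dipolar aprotic solvent the chelated phenol is deprotonated and O-alkylated by the primary allylic bromide.

**Step 8**
Reactants: 12 2,4-bis(methoxymethoxy)-6-(3-methylbut-2-enyloxy)benzaldehyde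
Product: 15 6-hydroxy-2,4-bis(methoxymethoxy)-3-(3-methylbut-2-enyl)benzaldehyde, via ortho-dienone 13 (not isolated), via para-dienone 14 (not isolated)
Conditions: N,N-diethylaniline, 200 °C, Ar, 2–3 h
Reagents that add atoms: none
Why: In this para-Claisen–Cope rearrangement the first [3,3] shift goes to the only free ortho carbon, the crowded reverse-prenyl dienone relays by a second [3,3] shift to the para carbon between the two OMOM groups, and tautomerisation frees the OH that will become O1.

**Step 9**
Reactants: 15 6-hydroxy-2,4-bis(methoxymethoxy)-3-(3-methylbut-2-enyl)benzaldehyde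
Product: 16 6-(allyloxy)-2,4-bis(methoxymethoxy)-3-(3-methylbut-2-enyl)benzaldehyde
Conditions: allyl bromide (1.5 equiv), K2CO3, DMF, 50 °C
Reagents that add atoms: allyl bromide, C=CCBr
Why: Williamson ether synthesis puts an allyl group, which is orthogonal to MOM and stable to enolates, on exactly the oxygen that must close the pyranone, and this fixes the 6-prenyl rather than the 8-prenyl regiochemistry.

**Step 10**
Reactants: 9 allyl 2-[2,4-bis(methoxymethoxy)-3-(3-methylbut-2-enyl)phenyl]acetate; 16 6-(allyloxy)-2,4-bis(methoxymethoxy)-3-(3-methylbut-2-enyl)benzaldehyde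
Product: 18 allyl 3-[6-(allyloxy)-2,4-bis(methoxymethoxy)-3-(3-methylbut-2-enyl)phenyl]-2-[2,4-bis(methoxymethoxy)-3-(3-methylbut-2-enyl)phenyl]-3-hydroxypropanoate (syn/anti mixture of racemates), via lithium enolate 17 (not isolated)
Conditions: 9 (1.1 equiv), LDA (1.15 equiv, commercial solution), THF, −78 °C, 45 min; 16, −78 °C, 2 h; AcOH quench at −78 °C
Reagents that add atoms: none
Why: A directed intermolecular aldol addition of a preformed ester enolate to a non-enolisable aldehyde forms the C3–C4 bond, the cold quench prevents retro-aldol and enolate Claisen shift, and the two new stereocentres are set without control because both are destroyed in steps 11–13.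

**Step 11**
Reactants: 18 aldol adduct
Product: 19 allyl 3-[6-(allyloxy)-2,4-bis(methoxymethoxy)-3-(3-methylbut-2-enyl)phenyl]-2-[2,4-bis(methoxymethoxy)-3-(3-methylbut-2-enyl)phenyl]-3-oxopropanoate
Conditions: IBX (2 equiv), DMSO, rt
Reagents that add atoms: none
Why: IBX oxidation converts the hindered benzylic β-hydroxy ester to the β-keto ester under essentially neutral conditions, without over-oxidising the 1,3-dicarbonyl and without touching alkenes, allyl groups or MOM groups.

**Step 12**
Reactants: 19 β-keto allyl ester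
Product: 22 1-[6-hydroxy-2,4-bis(methoxymethoxy)-3-(3-methylbut-2-enyl)phenyl]-2-[2,4-bis(methoxymethoxy)-3-(3-methylbut-2-enyl)phenyl]ethanone, via β-keto acid 20 (not isolated), via O-allyl deoxybenzoin 21 (not isolated)
Conditions: Pd(PPh3)4 (10 mol %), morpholine (10 equiv), THF, rt → 40 °C
Reagents that add atoms: none
Why: In this Tsuji–Trost deallylation Pd(0) ionises the allyl ester and the allyl ether of the acyl-stabilised phenol, excess morpholine traps the π-allyl units before C-allylation can compete, and the α-aryl β-keto acid decarboxylates spontaneously.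

**Step 13**
Reactants: 22 2-hydroxydeoxybenzoin
Product: 24 5,7-bis(methoxymethoxy)-3-[2,4-bis(methoxymethoxy)-3-(3-methylbut-2-enyl)phenyl]-6-(3-methylbut-2-enyl)chromen-4-one, via enaminone 23 (not isolated)
Conditions: DMF-DMA (5 equiv), toluene, 100 °C
Reagents that add atoms: N,N-dimethylformamide dimethyl acetal (DMF-DMA), COC(OC)N(C)C
Why: In the deoxybenzoin/DMF-DMA isoflavone synthesis the acidic benzylic CH2 condenses with the amide acetal to an enaminone, and the only free phenol adds and expels dimethylamine (addition–elimination) to close the pyranone.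

**Step 14**
Reactants: 24 tetra-MOM isoflavone
Product: 25 target
Conditions: HCl (ca. 1 M in MeOH), MeOH–THF, 40 °C, monitored and stopped at full conversion
Reagents that add atoms: none
Why: Acid-catalysed transacetalisation to methanol removes all four aryl MOM groups at a temperature and acid strength low enough that the o-prenylphenols do not cyclise to chromans.

**Compound list**
1 | resorcinol | Oc1cccc(O)c1 | starting material
2 | 1,3-bis(methoxymethoxy)benzene | COCOc1cccc(OCOC)c1 | intermediate
3 | 2,6-bis(methoxymethoxy)phenyllithium | [Li]c1c(OCOC)cccc1OCOC | intermediate (not isolated)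
4 | 1,3-bis(methoxymethoxy)-2-(3-methylbut-2-enyl)benzene | COCOc1cccc(OCOC)c1CC=C(C)C | intermediate
5 | 2,4-bis(methoxymethoxy)-3-(3-methylbut-2-enyl)phenyllithium | [Li]c1ccc(OCOC)c(CC=C(C)C)c1OCOC | intermediate (not isolated)
6 | 2-[2,4-bis(methoxymethoxy)-3-(3-methylbut-2-enyl)phenyl]ethanol | OCCc1ccc(OCOC)c(CC=C(C)C)c1OCOC | intermediate
7 | 2-[2,4-bis(methoxymethoxy)-3-(3-methylbut-2-enyl)phenyl]acetaldehyde | O=CCc1ccc(OCOC)c(CC=C(C)C)c1OCOC | intermediate (not isolated)
8 | 2-[2,4-bis(methoxymethoxy)-3-(3-methylbut-2-enyl)phenyl]acetic acid | OC(=O)Cc1ccc(OCOC)c(CC=C(C)C)c1OCOC | intermediate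
9 | allyl 2-[2,4-bis(methoxymethoxy)-3-(3-methylbut-2-enyl)phenyl]acetate | C=CCOC(=O)Cc1ccc(OCOC)c(CC=C(C)C)c1OCOC | intermediate
10 | 2,4,6-trihydroxybenzaldehyde | O=Cc1c(O)cc(O)cc1O | starting material
11 | 2-hydroxy-4,6-bis(methoxymethoxy)benzaldehyde | O=Cc1c(O)cc(OCOC)cc1OCOC | intermediate
12 | 2,4-bis(methoxymethoxy)-6-(3-methylbut-2-enyloxy)benzaldehyde | O=Cc1c(OCC=C(C)C)cc(OCOC)cc1OCOC | intermediate
13 | 2,4-bis(methoxymethoxy)-5-(2-methylbut-3-en-2-yl)-6-oxocyclohexa-1,3-diene-1-carbaldehyde (racemic ortho-dienone) | O=CC1=C(OCOC)C=C(OCOC)C(C(C)(C)C=C)C1=O | intermediate (not isolated)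
14 | 2,4-bis(methoxymethoxy)-3-(3-methylbut-2-enyl)-6-oxocyclohexa-1,4-diene-1-carbaldehyde (racemic para-dienone) | O=CC1=C(OCOC)C(CC=C(C)C)C(OCOC)=CC1=O | intermediate (not isolated)
15 | 6-hydroxy-2,4-bis(methoxymethoxy)-3-(3-methylbut-2-enyl)benzaldehyde | O=Cc1c(O)cc(OCOC)c(CC=C(C)C)c1OCOC | intermediate
16 | 6-(allyloxy)-2,4-bis(methoxymethoxy)-3-(3-methylbut-2-enyl)benzaldehyde | O=Cc1c(OCC=C)cc(OCOC)c(CC=C(C)C)c1OCOC | intermediate
17 | lithium enolate of 9 (enolate geometry not defined) | C=CCOC(O[Li])=Cc1ccc(OCOC)c(CC=C(C)C)c1OCOC | intermediate (not isolated)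
18 | aldol adduct, allyl 2,3-diaryl-3-hydroxypropanoate (syn/anti mixture, racemic) | C=CCOC(=O)C(c1ccc(OCOC)c(CC=C(C)C)c1OCOC)C(O)c1c(OCC=C)cc(OCOC)c(CC=C(C)C)c1OCOC | intermediate
19 | allyl 2,3-diaryl-3-oxopropanoate (racemic, labile centre, keto/enol) | C=CCOC(=O)C(c1ccc(OCOC)c(CC=C(C)C)c1OCOC)C(=O)c1c(OCC=C)cc(OCOC)c(CC=C(C)C)c1OCOC | intermediate
20 | 2,3-diaryl-3-oxopropanoic acid, aryl allyl ether still in place (racemic) | OC(=O)C(c1ccc(OCOC)c(CC=C(C)C)c1OCOC)C(=O)c1c(OCC=C)cc(OCOC)c(CC=C(C)C)c1OCOC | intermediate (not isolated)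
21 | 1-[6-(allyloxy)-2,4-bis(methoxymethoxy)-3-(3-methylbut-2-enyl)phenyl]-2-[2,4-bis(methoxymethoxy)-3-(3-methylbut-2-enyl)phenyl]ethanone | O=C(Cc1ccc(OCOC)c(CC=C(C)C)c1OCOC)c1c(OCC=C)cc(OCOC)c(CC=C(C)C)c1OCOC | intermediate (not isolated)
22 | 1-[6-hydroxy-2,4-bis(methoxymethoxy)-3-(3-methylbut-2-enyl)phenyl]-2-[2,4-bis(methoxymethoxy)-3-(3-methylbut-2-enyl)phenyl]ethanone | O=C(Cc1ccc(OCOC)c(CC=C(C)C)c1OCOC)c1c(O)cc(OCOC)c(CC=C(C)C)c1OCOC | intermediate
23 | 3-(dimethylamino)-1,2-diarylprop-2-en-1-one (enaminone of 22, geometry not defined) | CN(C)C=C(c1ccc(OCOC)c(CC=C(C)C)c1OCOC)C(=O)c1c(O)cc(OCOC)c(CC=C(C)C)c1OCOC | intermediate (not isolated)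
24 | 5,7,2',4'-tetrakis(methoxymethoxy)-6,3'-diprenylisoflavone | COCOc1ccc(-c2coc3cc(OCOC)c(CC=C(C)C)c(OCOC)c3c2=O)c(OCOC)c1CC=C(C)C | intermediate
25 | 5,7,2',4'-tetrahydroxy-6,3'-diprenylisoflavone (achiral) | CC(C)=CCc1c(O)ccc(-c2coc3cc(O)c(CC=C(C)C)c(O)c3c2=O)c1O | target

**Step count and risks**

Total steps: 14. Longest linear sequence: 10 (steps 1–5 and 10–14, from resorcinol). The ring-A branch contributes 4 steps before the union.

**Step 10, aldol addition.** Both carbons being joined are crowded and the aldehyde is electron-rich, so the aldolate may revert. The fallback sets out from 16 (together with 9) and returns at 19, which makes step 11 unnecessary. Aldehyde 16 is oxidised (NaClO2, NaH2PO4, large excess of 2-methyl-2-butene, t-BuOH–H2O) to 6-(allyloxy)-2,4-bis(methoxymethoxy)-3-(3-methylbut-2-enyl)benzoic acid F4. CDI in THF then converts this to 1-[6-(allyloxy)-2,4-bis(methoxymethoxy)-3-(3-methylbut-2-enyl)benzoyl]imidazole F5. Two equivalents of enolate 17 are C-acylated by this acyl imidazole in a crossed Claisen condensation. That reaction is irreversible because the β-keto ester 19 is deprotonated as it forms.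

**Step 8, para-Claisen–Cope at 200 °C.** The ortho-dienone may simply tautomerise to the reverse-prenyl phenol, or the aldehyde may suffer at this temperature. The fallback sets out from 10 and returns at 16, and it replaces the sigmatropic relay by direct C-alkylation followed by steric differentiation.
- 10 is C-prenylated (prenyl bromide, aq. KOH, 0 °C). The two free ring carbons are equivalent, so only one mono-C-prenyl isomer can form: 2,4,6-trihydroxy-3-(3-methylbut-2-enyl)benzaldehyde F1.
- One equivalent of MOMCl/K2CO3 caps the only non-chelated hydroxyl, giving 2,6-dihydroxy-4-(methoxymethoxy)-3-(3-methylbut-2-enyl)benzaldehyde F2.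
- One equivalent of allyl bromide/K2CO3 alkylates the less hindered ortho hydroxyl, the one next to ring H, giving 6-(allyloxy)-2-hydroxy-4-(methoxymethoxy)-3-(3-methylbut-2-enyl)benzaldehyde F3.
- NaH/MOMCl caps the remaining hindered hydroxyl and delivers 16.

**Step 14, Brønsted-acid MOM removal.** Two o-prenylphenol units are liberated, so cyclisation to dimethylchromans is the danger. The fallback sets out from 24 and returns at 25, and it exchanges the protecting groups without any protic acid. TESOTf with 2,2'-bipyridyl in MeCN at 0 °C → rt converts the four aryl MOM ethers directly into silyl ethers. The product is 5,7,2',4'-tetrakis(triethylsilyloxy)-6,3'-diprenylisoflavone F6. Fluoride (TBAF buffered with AcOH, THF, 0 °C) then releases 25.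

**Further compounds**
F1 | step 8 | 2,4,6-trihydroxy-3-(3-methylbut-2-enyl)benzaldehyde | O=Cc1c(O)cc(O)c(CC=C(C)C)c1O
F2 | step 8 | 2,6-dihydroxy-4-(methoxymethoxy)-3-(3-methylbut-2-enyl)benzaldehyde | O=Cc1c(O)cc(OCOC)c(CC=C(C)C)c1O
F3 | step 8 | 6-(allyloxy)-2-hydroxy-4-(methoxymethoxy)-3-(3-methylbut-2-enyl)benzaldehyde | O=Cc1c(OCC=C)cc(OCOC)c(CC=C(C)C)c1O
F4 | step 10 | 6-(allyloxy)-2,4-bis(methoxymethoxy)-3-(3-methylbut-2-enyl)benzoic acid | OC(=O)c1c(OCC=C)cc(OCOC)c(CC=C(C)C)c1OCOC
F5 | step 10 | 1-[6-(allyloxy)-2,4-bis(methoxymethoxy)-3-(3-methylbut-2-enyl)benzoyl]imidazole | O=C(n1ccnc1)c1c(OCC=C)cc(OCOC)c(CC=C(C)C)c1OCOC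
F6 | step 14 | 5,7,2',4'-tetrakis(triethylsilyloxy)-6,3'-diprenylisoflavone | CC[Si](CC)(CC)Oc1ccc(-c2coc3cc(O[Si](CC)(CC)CC)c(CC=C(C)C)c(O[Si](CC)(CC)CC)c3c2=O)c(O[Si](CC)(CC)CC)c1CC=C(C)C
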